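All runs are simulated with constants of no real substance, noise included.

The vessel starts with its solid substrate undissolved, and I treat that solid as a tank draining into the liquid.

| setting | south-east | north-west | flask |
|---|---|---|---|
| solid substrate | 0.20 M | 0.13 M | 0.20 M |
| partner | 0.20 M | 0.20 M | 0.200 M |
| temperature | 25 °C | 20 °C | 25 °C |
| remark | the very flask that is asked about, followed so far | run made earlier |  |
| time |  |  | 2.0 d |

- south-east (time / h: target / %, solid substrate / %): 6.00: 68.4, 0; 15.0: 68.4, 0; 20.0: 68.2, 0.2; 30.0: 68.9, 0; 40.0: 68.8, 0; 50.0: 68.2, 0.1
- north-west (time / h: target / %, solid substrate / %): 0.133: 0.8, 95.0; 0.417: 6.0, 84.9; 0.667: 12.5, 76.1; 1.00: 19.9, 65.7; 1.50: 31.8, 48.5; 2.00: 42.9, 32.2; 2.50: 53.7, 16.3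

(readings scatter by 0.3 percentage points)

- zeta: change nothing and wait 25 h more
- beta: at 2.0 d add partner, 100% of the amount charged, then wait 25 h
- theta: at 2.0 d raise the temperature by 15 K, then wait 25 h

- the volume of additions can be left aside
- the analysis behind the earlier runs scatters by 0.3 percentage points, standard deviation
- at the start none of the solid substrate is in solution
- a reading or a percentage of target counts all its forms, free or not

- target, in percent of the solid substrate first charged, at 2.0 d
- what to do for the largest gain in target; "none" if nothing gains more than 2 percentage points (zeta / beta / theta / none)
- target present, in percent of the solid substrate first charged, after zeta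
- target present, in percent of the solid substrate first charged, after beta

In the north-west run, the solid falls from 65.7% at 1.00 h to 16.3% at 2.50 h. That is a drain of 0.329 h⁻¹ as a fraction of that run's charge. The south-east flask holds 1.54 times that charge. The north-west run is colder than this flask, but I assume the same amount leaves per hour. My emptying time, the crossing at which the tank stops feeding the liquid, is then the estimate 4.67 h.

The first south-east reading, at 6.00 h, comes later than this and shows solid at 0%. The asked time is ten times the emptying time, so I read this flask as well past the crossing.

Now the bracket. Partner is charged at 100% of the solid, so if one partner goes into one target, that is the bound from above. The readings past the crossing tighten it: none lies above 68.9% or below 68.2%, and I place target at the asked time between those two. The last south-east reading shows 0.1% of solid, less than the 2 percentage points an option must gain, and the south-east readings of target span 0.7 points, so I choose none.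

The forecast gives 68.5%, from 68.2% to 68.8%, which lies inside my bracket. It also gives 68.5% after waiting, 68.5% after adding partner, and none as the best choice, on the ground that “No substrate remains to convert and target shows no decay”.

    solid substrate ⇌ dissolved substrate, rate k1*(cs1 - [dissolved substrate]) while solid is left; crystals form when [dissolved substrate] > cs1 (solubility = 0.0630 M, k = 0.0140 min⁻¹)
    dissolved substrate + partner → target (k = 0.370 M⁻¹ min⁻¹, Ea = 54.0 kJ mol⁻¹)
    2 dissolved substrate → side product (k = 1.00 M⁻¹ min⁻¹, Ea = 63.0 kJ mol⁻¹)
    solid product ⇌ target, rate k4*(cs4 - [target]) while solid is left; crystals form when [target] > cs4 (solubility = 43.0 mM, k = 2.50 min⁻¹)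
    (constants at 25 °C)

The flask gives 68.6%, and 68.6% and 68.6% after waiting and after adding partner, and heating gains 0 points, so the best choice is none. In this flask at 4.80 h, just later than the emptying time, solid substrate, the limiting reagent here, stands at 0%, with dissolved substrate at 3.06%. A neighbour flask with the same solid charge and 0.080 M of partner, if I take the same drain there, is read at ten times the emptying time. It too shows solid at 0%, with target, all forms counted, at 34.0%.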